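Divide each rate in these flasks by Xa times Xb, and watch what that quotient does as Xp builds up.

| setting | eta | delta | alpha | gamma |
|---|---|---|---|---|
| Xa | 0.150 M | 0.0750 M | 0.450 M | 0.150 M |
| Xb | 0.165 M | 0.0900 M | 0.165 M | 0.165 M |
| Xc | 7.50 × 10⁻⁴ M | 7.50 × 10⁻⁴ M | 7.50 × 10⁻⁴ M | 7.50 × 10⁻⁴ M |
| Xp |  |  |  | 0.0450 M |
| time |  |  |  | 20 min |

| run | time / min | [Xa] / M |
|---|---|---|
| eta run | 0.89 | 0.1472 |
| eta run | 2.7 | 0.1384 |
| eta run | 5.2 | 0.1239 |
| eta run | 8.2 | 0.1012 |
| eta run | 12 | 0.0737 |
| eta run | 16 | 0.0520 |
| eta run | 20 | 0.0366 |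
| delta run | 0.89 | 0.0734 |
| delta run | 2.7 | 0.0702 |
| delta run | 5.2 | 0.0649 |
| delta run | 8.2 | 0.0587 |
| delta run | 12 | 0.0509 |
| delta run | 16 | 0.0423 |
| delta run | 20 | 0.0362 |
| alpha run | 0.89 | 0.4447 |
| alpha run | 2.7 | 0.4197 |
| alpha run | 5.2 | 0.3560 |
| alpha run | 8.2 | 0.3040 |
| alpha run | 12 | 0.2876 |
| alpha run | 16 | 0.2853 |
| alpha run | 20 | 0.2850 |

(each reading ± 4 × 10⁻⁴ M)

- reaction order in [Xb] at the outset, round the charge of the eta run, defined at two percent of the Xa turned into Xp
- reaction order in [Xa] at the outset, round the charge of the eta run, defined at two percent of the Xa turned into Xp (one fixed amount of Xp, the same in the runs compared)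
- the delta run starts with 0.0750 M less of Xa and of Xb than the eta run, and with no Xp. Compared where both hold the same amount of Xa, once fifteen percent of what the delta run was charged with has turned into Xp, is the delta run faster, slower or alike (within a tenth)?
- Xa in the gamma run at 20 min, as a share of the Xa charged

- Overall: Xa + Xb -> Xp, with Xc as catalyst.
- Constant volume, constant temperature.
- Bound and free are read together.
- "The second partner" is Xb.
- An order is taken over about fifteen percent of the charge, up and down.

The alpha run ends at 0.2850 M of Xa, a loss of 0.165 M against 0.165 M of Xb charged. So one Xb goes with one Xa, Xb is the limiting reagent there, and the Xp made is read as the Xa lost.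

That lets the quotient be read from the eta run. Between its first two readings, at 7.20 mM of Xp, it is 0.216 M⁻¹ min⁻¹. Between 12 min and 16 min, at 0.0871 M of Xp, it is 1.11 M⁻¹ min⁻¹, larger. So Xp appears to help its own making (autocatalysis), and a straight line through the two readings has slope 11.2 M⁻² min⁻¹.

That line reads 0.0121 M at the outset of the eta run, the crossover amount: the Xp at which the part of the rate helped by Xp equals the part that needs none.

Two percent of the eta charge is 3.00 mM of Xp, less than the crossover amount. So on that line 80.1% of the eta run's rate at that point needs no Xp, and my reckoning puts no number on the orders asked.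

At the point asked of the delta run, the two flasks hold equal Xa and equal Xb, with 0.0112 M of Xp in the delta run and 0.0862 M in the eta run. With the crossover amount held fixed, the delta run's rate stands at 0.238 of the eta run's, so the delta run is slower.

The gamma run has the eta charge of Xa, Xb and Xc, and starts with 3.71 crossover amounts of Xp. Integrated from there, the quotient law brings Xa to 0.0300 M at 13.7 min and to 0.0150 M at 22.9 min. Interpolating the logarithm between those two points puts Xa at 20 min at about 12.4% of the charge.

The forecast gives 0.5 for Xb, 0.7 for Xa, slower for the delta run and 11% for the gamma run, lower than my figure, and says of the rising quotient: “so the reaction is autocatalytic”.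

The flask gives 0.57 for Xb, 0.44 for Xa, slower for the delta run and 12.0% for the gamma run. At the shared Xa, the delta run goes at 0.37 of the eta run's rate, more than the 0.238 reckoned.

    Xc + Xa ⇌ Xc.Xa, settled at all times (11.40 M⁻¹)
    Xc.Xa + Xb ⇌ Xc.Xa.Xb, settled at all times (20.60 M⁻¹)
    Xc.Xa.Xb → Xp + Xc (4.734 min⁻¹)
    Xa + Xb → Xp (0.02418 M⁻¹ min⁻¹)
    Xa + Xb + Xp → 2 Xp (9.720 M⁻² min⁻¹)

Set into the same ratio, 0.37 asks for a crossover amount of 0.0322 M at the Xa and Xb the two flasks then share, above the 0.0121 M read at the outset of the eta run.

(The data stem from a simulated flask on assumed constants; noise was put on by code.)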